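## Retrosynthetic overview

1. Target ⇒ ester methanolysis of a tri-ester ⇒ aromatic Claisen [3,3] rearrangement of an aryl allyl ether (sets the diarylmethine carbon and the E-alkene by 1,3-chirality transfer) ⇒ late Mitsunobu C–O union of a chalcone phenol and a diarylheptanoid allylic alcohol, two halves of about equal size.
2. Chalcone half ⇐ Claisen–Schmidt condensation with benzaldehyde ⇐ acetophenone from resorcinol (Nencki acetylation, pivaloylation, O-methylation, ketone-directed ortho C–H oxygenation).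
3. Heptanoid half ⇐ anti-selective Evans–Tishchenko reduction of a β-hydroxy enone ⇐ Heck coupling of 4-iodophenyl pivalate with a hydroxy vinyl ketone ⇐ Weinreb amide ⇐ Noyori hydrogenation of benzylated methyl acetoacetate.
4. No ring is built: the four benzene rings come intact from resorcinol, benzaldehyde, 4-iodophenol and benzyl bromide.

Assumption: pivaloyl chloride, iodomethane, PhI(OCOCF3)2, MeNHOMe·HCl and acetaldehyde are treated as reagents; all carbon-skeleton building blocks are numbered starting materials.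

## Route

Step 1
Reactants: 1 resorcinol; 2 acetic acid
Product: 3 1-(2,4-dihydroxyphenyl)ethanone
Conditions: AcOH (neat), ZnCl2, 140–150 °C
Reagents that add atoms: none
Why: Nencki-type Friedel–Crafts acylation puts the acetyl group at C4 of resorcinol (ortho to one OH, para to the other), and the chelated, deactivated product is not acylated again.

Step 2
Reactants: 3 1-(2,4-dihydroxyphenyl)ethanone
Product: 4 4-acetyl-3-hydroxyphenyl pivalate
Conditions: PivCl (1.05 equiv), Et3N, CH2Cl2, 0 °C
Reagents that add atoms: pivaloyl chloride, CC(C)(C)C(=O)Cl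
Why: Selective O-acylation works because the 2-OH is hydrogen-bonded to the ketone, so only the free, more acidic 4-OH is esterified.

Step 3
Reactants: 4 4-acetyl-3-hydroxyphenyl pivalate
Product: 5 4-acetyl-3-methoxyphenyl pivalate
Conditions: MeI, K2CO3, DMF, 40 °C
Reagents that add atoms: iodomethane, CI
Why: Williamson O-methylation of the remaining chelated phenol proceeds under anhydrous carbonate conditions that the hindered pivalate survives.

Step 4
Reactants: 5 4-acetyl-3-methoxyphenyl pivalate
Product: 7 4-acetyl-3-hydroxy-5-methoxyphenyl pivalate, via aryl trifluoroacetate 6 (not isolated)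
Conditions: Pd(OAc)2 (5 mol %), PhI(OCOCF3)2 (2 equiv), ClCH2CH2Cl, 80 °C; then H2O/MeOH work-up
Reagents that add atoms: [bis(trifluoroacetoxy)iodo]benzene, O=C(O[I](OC(=O)C(F)(F)F)c1ccccc1)C(F)(F)F
Why: Ketone-directed ortho C–H oxygenation (cyclopalladation, oxidation by the iodine reagent, C–O reductive elimination) can only occur at the single free ortho position, and the labile trifluoroacetate is hydrolysed on work-up.

Step 5
Reactants: 7 4-acetyl-3-hydroxy-5-methoxyphenyl pivalate; 8 benzaldehyde
Product: 10 3-hydroxy-5-methoxy-4-[(2E)-3-phenylprop-2-enoyl]phenyl pivalate, via aldol adduct 9 (not isolated)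
Conditions: PhCHO (1.2 equiv), BF3·OEt2 (0.5 equiv), 1,4-dioxane, rt; aq. work-up
Reagents that add atoms: none
Why: Lewis acid-mediated Claisen–Schmidt condensation (aldol addition, then dehydration to the conjugated E-enone) avoids base and so keeps the aryl pivalate.

Step 6
Reactants: 11 4-iodophenol
Product: 12 4-iodophenyl pivalate
Conditions: PivCl, Et3N, DMAP (cat.), CH2Cl2, 0 °C → rt
Reagents that add atoms: pivaloyl chloride, CC(C)(C)C(=O)Cl
Why: Simple O-acylation protects the phenol as an ester that is mildly electron-withdrawing and so later disfavours ionisation of the cinnamyl-type system.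

Step 7
Reactants: 13 methyl acetoacetate; 14 benzyl bromide
Product: 16 methyl 3-oxo-5-phenylpentanoate, via acetoacetate dianion 15 (not isolated)
Conditions: NaH, THF, 0 °C; n-BuLi, 0 °C; BnBr, 0 °C → rt; aq. HCl
Reagents that add atoms: none
Why: Weiler dianion alkylation works because the more basic terminal carbanion of the dianion is the one alkylated by benzyl bromide in an SN2 reaction.

Step 8
Reactants: 16 methyl 3-oxo-5-phenylpentanoate
Product: 17 methyl (3R)-3-hydroxy-5-phenylpentanoate
Conditions: H2 (50 atm), RuCl2[(R)-BINAP] (0.2 mol %), MeOH, 50 °C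
Reagents that add atoms: none
Why: Noyori asymmetric hydrogenation of the chelating β-keto ester delivers hydrogen to one face and sets the (3R) carbinol (same sense as methyl acetoacetate giving the (R)-hydroxy ester with the (R)-ligand) in ≥97% ee.

Step 9
Reactants: 17 methyl (3R)-3-hydroxy-5-phenylpentanoate
Product: 18 (3R)-3-hydroxy-N-methoxy-N-methyl-5-phenylpentanamide
Conditions: MeNHOMe·HCl, i-PrMgCl, THF, −20 → 0 °C; aq. NH4Cl
Reagents that add atoms: N,O-dimethylhydroxylamine hydrochloride, CNOC.Cl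
Why: Weinreb amide formation by aminolysis of the ester with the magnesium amide tolerates the free hydroxyl (as its alkoxide) and does not touch the stereocentre.

Step 10
Reactants: 18 (3R)-3-hydroxy-N-methoxy-N-methyl-5-phenylpentanamide; 19 vinylmagnesium bromide
Product: 21 (5R)-5-hydroxy-7-phenylhept-1-en-3-one, via magnesium hemiaminal 20 (not isolated)
Conditions: CH2=CHMgBr (3.5 equiv), THF, −78 → 0 °C; inverse quench into cold 1 M HCl
Reagents that add atoms: none
Why: In this Weinreb ketone synthesis the Grignard reagent adds once to give a stable magnesium chelate that collapses to the vinyl ketone only on acidic quench, which also stops the liberated amine adding to the enone.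

Step 11
Reactants: 21 (5R)-5-hydroxy-7-phenylhept-1-en-3-one; 12 4-iodophenyl pivalate
Product: 22 4-[(1E,5R)-5-hydroxy-3-oxo-7-phenylhept-1-en-1-yl]phenyl pivalate
Conditions: Pd(OAc)2 (5 mol %), NaHCO3, n-Bu4NCl, DMF, 45 °C
Reagents that add atoms: none
Why: The Mizoroki–Heck reaction under Jeffery conditions arylates the terminal carbon of the electron-poor alkene and gives the E-enone by syn-β-hydride elimination, with bicarbonate mild enough to spare the β-hydroxy ketone.

Step 12
Reactants: 22 4-[(1E,5R)-5-hydroxy-3-oxo-7-phenylhept-1-en-1-yl]phenyl pivalate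
Product: 24 4-[(1E,3S,5R)-5-acetoxy-3-hydroxy-7-phenylhept-1-en-1-yl]phenyl pivalate, via samarium hemiacetal 23 (not isolated)
Conditions: MeCHO (6 equiv), SmI2 (20 mol %), THF, −10 °C
Reagents that add atoms: acetaldehyde, CC=O
Why: In the Evans–Tishchenko reduction the samarium-bound hemiacetal delivers hydride intramolecularly through a six-membered chair transition state, which sets the new (3S) carbinol anti to the existing oxygen (dr > 20:1) and leaves that oxygen as its acetate.

Step 13
Reactants: 10 3-hydroxy-5-methoxy-4-[(2E)-3-phenylprop-2-enoyl]phenyl pivalate; 24 4-[(1E,3S,5R)-5-acetoxy-3-hydroxy-7-phenylhept-1-en-1-yl]phenyl pivalate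
Product: 26 4-[(1E,3R,5R)-5-acetoxy-3-{3-methoxy-5-(pivaloyloxy)-2-[(2E)-3-phenylprop-2-enoyl]phenoxy}-7-phenylhept-1-en-1-yl]phenyl pivalate, via alkoxyphosphonium phenoxide 25 (not isolated)
Conditions: PPh3, DIAD, toluene, 0 °C → rt
Reagents that add atoms: none
Why: In this Mitsunobu etherification the phenoxide displaces the activated oxygen in an SN2 reaction with inversion, turning the (3S) alcohol into the (3R) aryl ether, as is established for Evans–Tishchenko monoesters.

Step 14
Reactants: 26 the aryl allyl ether from step 13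
Product: 28 4-[(1R,2E,5R)-5-acetoxy-1-{2-hydroxy-4-methoxy-6-(pivaloyloxy)-3-[(2E)-3-phenylprop-2-enoyl]phenyl}-7-phenylhept-2-en-1-yl]phenyl pivalate, via ortho-dienone 27 (not isolated)
Conditions: Eu(fod)3 (10 mol %; fod = 6,6,7,7,8,8,8-heptafluoro-2,2-dimethyloctane-3,5-dionate), CHCl3, 60 °C, sealed tube
Reagents that add atoms: none
Why: The Lewis acid-catalysed aromatic Claisen rearrangement can only reach the free ortho carbon (the other is blocked by the acyl group), and its suprafacial chair transition state with the side chain equatorial gives the E-alkene and transfers the (3R) C–O chirality to the (1R) diarylmethine carbon before the dienone tautomerises to the phenol.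

Step 15
Reactants: 28 the tri-ester from step 14
Product: 29 (2E)-1-{2,4-dihydroxy-3-[(1R,2E,5R)-5-hydroxy-1-(4-hydroxyphenyl)-7-phenylhept-2-en-1-yl]-6-methoxyphenyl}-3-phenylprop-2-en-1-one
Conditions: K2CO3, MeOH/THF, 0 °C → rt; then cold 1 M HCl to pH 5
Reagents that add atoms: none
Why: Base-mediated transesterification (methanolysis) removes the two aryl pivalates and the secondary acetate without touching either stereocentre, and cold acidification returns the free chalcone.

## Compound list

1 | resorcinol | Oc1cccc(O)c1 | starting material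
2 | acetic acid | CC(=O)O | starting material
3 | 1-(2,4-dihydroxyphenyl)ethanone | CC(=O)c1ccc(O)cc1O | intermediate
4 | 4-acetyl-3-hydroxyphenyl pivalate | CC(=O)c1ccc(OC(=O)C(C)(C)C)cc1O | intermediate
5 | 4-acetyl-3-methoxyphenyl pivalate | COc1cc(OC(=O)C(C)(C)C)ccc1C(C)=O | intermediate
6 | 4-acetyl-3-methoxy-5-(trifluoroacetoxy)phenyl pivalate (formed in the flask) | COc1cc(OC(=O)C(C)(C)C)cc(OC(=O)C(F)(F)F)c1C(C)=O | intermediate
7 | 4-acetyl-3-hydroxy-5-methoxyphenyl pivalate | COc1cc(OC(=O)C(C)(C)C)cc(O)c1C(C)=O | intermediate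
8 | benzaldehyde | O=Cc1ccccc1 | starting material
9 | 3-hydroxy-4-(3-hydroxy-3-phenylpropanoyl)-5-methoxyphenyl pivalate (aldol adduct, racemic carbinol, formed in the flask) | COc1cc(OC(=O)C(C)(C)C)cc(O)c1C(=O)CC(O)c1ccccc1 | intermediate
10 | 3-hydroxy-5-methoxy-4-[(2E)-3-phenylprop-2-enoyl]phenyl pivalate (cardamonin 4'-O-pivalate) | COc1cc(OC(=O)C(C)(C)C)cc(O)c1C(=O)/C=C/c1ccccc1 | intermediate
11 | 4-iodophenol | Oc1ccc(I)cc1 | starting material
12 | 4-iodophenyl pivalate | CC(C)(C)C(=O)Oc1ccc(I)cc1 | intermediate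
13 | methyl acetoacetate | COC(=O)CC(C)=O | starting material
14 | benzyl bromide | BrCc1ccccc1 | starting material
15 | sodium lithium dianion (dienolate) of methyl acetoacetate (formed in the flask) | [Na+].[Li+].C=C([O-])C=C([O-])OC | intermediate
16 | methyl 3-oxo-5-phenylpentanoate | COC(=O)CC(=O)CCc1ccccc1 | intermediate
17 | methyl (3R)-3-hydroxy-5-phenylpentanoate | COC(=O)C[C@H](O)CCc1ccccc1 | intermediate
18 | (3R)-3-hydroxy-N-methoxy-N-methyl-5-phenylpentanamide | CON(C)C(=O)C[C@H](O)CCc1ccccc1 | intermediate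
19 | vinylmagnesium bromide | C=C[Mg]Br | starting material
20 | bis(bromomagnesium) salt of the tetrahedral N-methoxy-N-methyl hemiaminal, (5R), new centre undefined (formed in the flask) | C=CC(O[Mg]Br)(N(C)OC)C[C@H](O[Mg]Br)CCc1ccccc1 | intermediate
21 | (5R)-5-hydroxy-7-phenylhept-1-en-3-one | C=CC(=O)C[C@H](O)CCc1ccccc1 | intermediate
22 | 4-[(1E,5R)-5-hydroxy-3-oxo-7-phenylhept-1-en-1-yl]phenyl pivalate | CC(C)(C)C(=O)Oc1ccc(/C=C/C(=O)C[C@H](O)CCc2ccccc2)cc1 | intermediate
23 | hemiacetal of 22 with acetaldehyde, held on samarium as its alkoxide, hemiacetal carbon undefined (formed in the flask) | CC(C)(C)C(=O)Oc1ccc(/C=C/C(=O)C[C@H](OC(C)O)CCc2ccccc2)cc1 | intermediate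
24 | 4-[(1E,3S,5R)-5-acetoxy-3-hydroxy-7-phenylhept-1-en-1-yl]phenyl pivalate | CC(C)(C)C(=O)Oc1ccc(/C=C/[C@@H](O)C[C@H](OC(C)=O)CCc2ccccc2)cc1 | intermediate
25 | {(1E,3S,5R)-5-acetoxy-7-phenyl-1-[4-(pivaloyloxy)phenyl]hept-1-en-3-yl}oxytriphenylphosphonium salt of the phenoxide of 10 (formed in the flask) | CC(C)(C)C(=O)Oc1ccc(/C=C/[C@@H](O[P+](c2ccccc2)(c2ccccc2)c2ccccc2)C[C@H](OC(C)=O)CCc2ccccc2)cc1.COc1cc(OC(=O)C(C)(C)C)cc([O-])c1C(=O)/C=C/c1ccccc1 | intermediate
26 | 4-[(1E,3R,5R)-5-acetoxy-3-{3-methoxy-5-(pivaloyloxy)-2-[(2E)-3-phenylprop-2-enoyl]phenoxy}-7-phenylhept-1-en-1-yl]phenyl pivalate | COc1cc(OC(=O)C(C)(C)C)cc(O[C@@H](/C=C/c2ccc(OC(=O)C(C)(C)C)cc2)C[C@H](OC(C)=O)CCc2ccccc2)c1C(=O)/C=C/c1ccccc1 | intermediate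
27 | ortho-dienone (cyclohexa-2,4-dienone) tautomer of 28: ring A phenol carbon as C=O, the alkylated ring carbon sp3 and (S), side-chain centres as in 28 (formed in the flask) | COC1=C(C(=O)/C=C/c2ccccc2)C(=O)[C@@H]([C@H](/C=C/C[C@H](OC(C)=O)CCc2ccccc2)c2ccc(OC(=O)C(C)(C)C)cc2)C(OC(=O)C(C)(C)C)=C1 | intermediate
28 | 4-[(1R,2E,5R)-5-acetoxy-1-{2-hydroxy-4-methoxy-6-(pivaloyloxy)-3-[(2E)-3-phenylprop-2-enoyl]phenyl}-7-phenylhept-2-en-1-yl]phenyl pivalate | COc1cc(OC(=O)C(C)(C)C)c([C@H](/C=C/C[C@H](OC(C)=O)CCc2ccccc2)c2ccc(OC(=O)C(C)(C)C)cc2)c(O)c1C(=O)/C=C/c1ccccc1 | intermediate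
29 | (2E)-1-{2,4-dihydroxy-3-[(1R,2E,5R)-5-hydroxy-1-(4-hydroxyphenyl)-7-phenylhept-2-en-1-yl]-6-methoxyphenyl}-3-phenylprop-2-en-1-one | COc1cc(O)c([C@H](/C=C/C[C@H](O)CCc2ccccc2)c2ccc(O)cc2)c(O)c1C(=O)/C=C/c1ccccc1 | target

## Step count and risks

Total step count: 15.
Longest linear sequence: 9 steps (steps 7–15, from methyl acetoacetate 13 and benzyl bromide 14), i.e. 0.60 of the total. The resorcinol branch is 8 steps (1–5, 13–15).

The three steps most likely to fail:

Step 4. The arene is electron-rich and the oxidant is strong, so over-oxidation or poor turnover of Pd(OAc)2 is possible. The fallback installs the third oxygen before the ketone instead of by C–H oxygenation of the ketone; it sets out from resorcinol 1 and comes back at phenol 7. Resorcinol is protected (MOMCl, i-Pr2NEt) as 1,3-bis(methoxymethoxy)benzene F1. Sterically controlled C–H borylation ([Ir(OMe)(cod)]2, dtbpy, B2pin2, THF, 80 °C) gives 2-[3,5-bis(methoxymethoxy)phenyl]-4,4,5,5-tetramethyl-1,3,2-dioxaborolane F2, which is oxidised (H2O2, NaOH) to 3,5-bis(methoxymethoxy)phenol F3. Methylation (MeI, K2CO3) gives 1-methoxy-3,5-bis(methoxymethoxy)benzene F4, and HCl/MeOH gives 5-methoxyresorcinol F5. Friedel–Crafts acetylation with acetic acid 2 and BF3·OEt2 gives 1-(2,4-dihydroxy-6-methoxyphenyl)ethanone F6; the regiochemistry is less clean than in step 4 and needs chromatography. Selective pivaloylation of the non-chelated 4-OH (PivCl, Et3N) then gives 7.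

Step 13. The phenol is hindered and hydrogen-bonded, and the activated allylic centre may react by SN2' or eliminate. The fallback separates the inversion from the C–O bond formation; it sets out from alcohol 24 and comes back at ether 26. Mitsunobu esterification of 24 with 4-nitrobenzoic acid (PPh3, DIAD), a far better partner than the phenol, gives the inverted ester 4-[(1E,3R,5R)-5-acetoxy-3-(4-nitrobenzoyloxy)-7-phenylhept-1-en-1-yl]phenyl pivalate F7. Allylic etherification of phenol 10 with F7 (Pd2(dba)3 as zerovalent palladium source, PPh3, Cs2CO3, THF) then proceeds with net retention by double inversion. The phenoxide attacks the alkyl-bearing allyl terminus, which keeps the styrene conjugation, and gives 26.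

Step 14. A para-Claisen or ionisation pathway could compete and erode regio- or stereocontrol, and Eu(fod)3 may cyclise the newly freed 2'-hydroxychalcone to a flavanone. The fallback rearranges before the enone is present; it sets out from acetophenone 7 and comes back at 28. Mitsunobu etherification of 7 with 24 gives 4-[(1E,3R,5R)-5-acetoxy-3-{2-acetyl-3-methoxy-5-(pivaloyloxy)phenoxy}-7-phenylhept-1-en-1-yl]phenyl pivalate F8. Thermal aromatic Claisen rearrangement (N,N-diethylaniline, 170 °C), which the simple acetophenone tolerates, gives 4-[(1R,2E,5R)-5-acetoxy-1-{3-acetyl-2-hydroxy-4-methoxy-6-(pivaloyloxy)phenyl}-7-phenylhept-2-en-1-yl]phenyl pivalate F9 with the same chirality transfer. BF3·OEt2-mediated Claisen–Schmidt condensation with benzaldehyde 8, as in step 5, then gives 28. This fallback addresses the enone-related failure modes, not an intrinsic loss of chirality transfer.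

## Further compounds

F1 | step 4 | 1,3-bis(methoxymethoxy)benzene | COCOc1cccc(OCOC)c1
F2 | step 4 | 2-[3,5-bis(methoxymethoxy)phenyl]-4,4,5,5-tetramethyl-1,3,2-dioxaborolane | COCOc1cc(OCOC)cc(c1)B1OC(C)(C)C(C)(C)O1
F3 | step 4 | 3,5-bis(methoxymethoxy)phenol | COCOc1cc(O)cc(OCOC)c1
F4 | step 4 | 1-methoxy-3,5-bis(methoxymethoxy)benzene | COCOc1cc(OC)cc(OCOC)c1
F5 | step 4 | 5-methoxyresorcinol | COc1cc(O)cc(O)c1
F6 | step 4 | 1-(2,4-dihydroxy-6-methoxyphenyl)ethanone | COc1cc(O)cc(O)c1C(C)=O
F7 | step 13 | 4-[(1E,3R,5R)-5-acetoxy-3-(4-nitrobenzoyloxy)-7-phenylhept-1-en-1-yl]phenyl pivalate | CC(C)(C)C(=O)Oc1ccc(/C=C/[C@H](OC(=O)c2ccc(cc2)[N+](=O)[O-])C[C@H](OC(C)=O)CCc2ccccc2)cc1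
F8 | step 14 | 4-[(1E,3R,5R)-5-acetoxy-3-{2-acetyl-3-methoxy-5-(pivaloyloxy)phenoxy}-7-phenylhept-1-en-1-yl]phenyl pivalate | COc1cc(OC(=O)C(C)(C)C)cc(O[C@@H](/C=C/c2ccc(OC(=O)C(C)(C)C)cc2)C[C@H](OC(C)=O)CCc2ccccc2)c1C(C)=O
F9 | step 14 | 4-[(1R,2E,5R)-5-acetoxy-1-{3-acetyl-2-hydroxy-4-methoxy-6-(pivaloyloxy)phenyl}-7-phenylhept-2-en-1-yl]phenyl pivalate | COc1cc(OC(=O)C(C)(C)C)c([C@H](/C=C/C[C@H](OC(C)=O)CCc2ccccc2)c2ccc(OC(=O)C(C)(C)C)cc2)c(O)c1C(C)=O
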